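**Plan**

- Ring A is numbered C1 (carbon bearing the 2,4-dibromophenoxy oxygen), C2 (OMe), C3 (H), C4–C6 (Br). Retrosynthetically, C5–Br goes back to a C5 amine (Sandmeyer), C4–Br and C6–Br to amine-directed brominations, the amine to a nitro group, and O–CH3 to a phenol.
- The resulting 2-aryloxy-4-nitrophenol is cut at C1–C6 and C3–C4 into an aryloxyacetone (C1–C2–C3) and nitromalonaldehyde (C4–C5–C6). The ketone is cut at its ArO–CH2 bond.
- Enabling feature: in ring A, C5 lies para to the C2 oxygen and between C4 and C6. This is the 4-nitrophenol pattern a ketone plus nitromalonaldehyde delivers, with nitrogen on the one carbon that can direct bromine to both neighbours while C3 stays C–H.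
- Forward: ring B is bought intact as 2,4-dibromophenol and O-alkylated, so the ether oxygen is in place before ring A exists. Ring A is then closed by a double aldol benzannulation, followed by methylation, reduction, dibromination and Sandmeyer bromination.
- Stereochemistry: the target has no stereocentre and no stereogenic double bond, so nothing has to be controlled.

Key step: step 2

Assumption: sodium nitromalonaldehyde is bought as its monohydrate and handled moist behind a shield, because the dry salt is impact-sensitive; ring A numbering is as defined above throughout.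

**Step 1**
Reactants: 1 2,4-dibromophenol; 2 chloroacetone (1-chloropropan-2-one)
Product: 3 1-(2,4-dibromophenoxy)propan-2-one
Conditions: K2CO3 (1.5 equiv), KI (0.1 equiv), acetone, reflux
Reagents that add atoms: none
Why: Williamson ether synthesis: the phenoxide of 1 should displace chloride from the α-chloro ketone by SN2 (iodide as Finkelstein catalyst), while the aryl bromides are inert to carbonate in acetone.

**Step 2**
Reactants: 3 1-(2,4-dibromophenoxy)propan-2-one; 4 sodium nitromalonaldehyde (sodium salt of 2-nitropropanedial)
Product: 7 2-(2,4-dibromophenoxy)-4-nitrophenol, via open-chain enone nitronate 5 (not isolated), via sodium nitrophenolate 6 (not isolated)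
Conditions: 4 (1.2 equiv), NaOH (1.5 equiv), EtOH/H2O (1:1), 20 °C, 3 d; then 2 M HCl, 0 °C
Reagents that add atoms: none
Why: Hydroxide enolises 3 toward its aryloxy-bearing methylene; this enolate adds to one formyl carbon of the nitromalonaldehyde anion and loses water (C1–C6) to give enone nitronate 5, after which the methyl-derived enolate carbon C3 attacks the remaining formyl carbon (C3–C4), and a second dehydration with tautomerisation of the former ketone carbonyl to C2–O− gives nitrophenolate 6, protonated on acidification to 7. The closest known reaction type is the classical condensation of sodium nitromalonaldehyde with ketones bearing two enolisable α-carbons to give 4-nitrophenols, applied here to an aryloxyacetone. Ring A closes in a 6-(enolendo)-exo-trig aldol mode, and aromatisation to a resonance-stabilised 4-nitrophenolate should make the sequence irreversible. No stereocentre is formed, and the double-bond geometry of 5 can equilibrate in the delocalised anion. The only selectivity needed is crossed condensation over self-condensation of 3: the dialdehyde is symmetric and has no α-hydrogen, so either order of bond formation gives the same ring with nitrogen on C5, and it is used in slight excess.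

**Step 3**
Reactants: 7 2-(2,4-dibromophenoxy)-4-nitrophenol
Product: 8 2-(2,4-dibromophenoxy)-1-methoxy-4-nitrobenzene
Conditions: MeI (1.5 equiv), K2CO3 (2 equiv), DMF, 25 °C
Reagents that add atoms: iodomethane, CI
Why: Williamson O-methylation: the acidic 4-nitrophenol is fully ionised by K2CO3 and its phenoxide is the only nucleophile present, so SN2 attack on iodomethane should be clean.

**Step 4**
Reactants: 8 2-(2,4-dibromophenoxy)-1-methoxy-4-nitrobenzene
Product: 9 3-(2,4-dibromophenoxy)-4-methoxyaniline
Conditions: SnCl2·2H2O (4.5 equiv), conc. HCl, EtOH, 60 °C; then aq. NaOH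
Reagents that add atoms: none
Why: Nitro-to-amine reduction by divalent tin chloride (stannous chloride reduction) runs through nitroso and hydroxylamine stages and, unlike hydrogenation over palladium, should leave the aryl C–Br bonds and both ethers untouched.

**Step 5**
Reactants: 9 3-(2,4-dibromophenoxy)-4-methoxyaniline
Product: 10 2,6-dibromo-3-(2,4-dibromophenoxy)-4-methoxyaniline
Conditions: NBS (2.05 equiv), MeCN, 0 °C to 20 °C, dark
Reagents that add atoms: N-bromosuccinimide, O=C1CCC(=O)N1Br
Why: Electrophilic aromatic bromination of a free aniline: the amino group on C5 directs to its ortho carbons C4 and C6 (its para carbon C2 carries the methoxy group), whereas C3 is meta to nitrogen and ring B is deactivated, so two equivalents of NBS should stop at the 2,6-dibromoaniline.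

**Step 6**
Reactants: 10 2,6-dibromo-3-(2,4-dibromophenoxy)-4-methoxyaniline
Product: 12 1,2,3-tribromo-4-(2,4-dibromophenoxy)-5-methoxybenzene, via arenediazonium bromide 11 (not isolated)
Conditions: t-BuONO (1.5 equiv), CuBr2 (1.2 equiv), MeCN, 0 °C to 60 °C
Reagents that add atoms: copper dibromide, Br[Cu]Br (bromine on C5); tert-butyl nitrite, CC(C)(C)ON=O (terminal nitrogen of 11 only, lost again as N2)
Why: Sandmeyer bromodediazoniation in its aprotic alkyl nitrite/CuBr2 form: tert-butyl nitrite should diazotise even this weakly basic, doubly ortho-substituted aniline, electron transfer from monovalent copper formed in situ expels N2, and the aryl radical takes bromine from divalent copper bromide at C5; the diazonium group is meta to the aryloxy oxygen, so cyclisation onto ring B cannot compete.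

**Compound list**

1 | 2,4-dibromophenol | Oc1ccc(Br)cc1Br | starting material
2 | chloroacetone (1-chloropropan-2-one) | CC(=O)CCl | starting material
3 | 1-(2,4-dibromophenoxy)propan-2-one | CC(=O)COc1ccc(Br)cc1Br | intermediate
4 | sodium nitromalonaldehyde (sodium salt of 2-nitropropanedial, supplied as monohydrate) | O=CC(C=O)=[N+]([O-])[O-].[Na+] | starting material
5 | sodium salt (nitronate form) of (3E)-4-(2,4-dibromophenoxy)-2-nitro-5-oxohex-3-enal, acetyl group cis to the nitronate carbon | CC(=O)/C(Oc1ccc(Br)cc1Br)=C\C(C=O)=[N+]([O-])[O-].[Na+] | intermediate (not isolated)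
6 | sodium 2-(2,4-dibromophenoxy)-4-nitrophenolate | [O-]c1ccc(cc1Oc1ccc(Br)cc1Br)[N+](=O)[O-].[Na+] | intermediate (not isolated)
7 | 2-(2,4-dibromophenoxy)-4-nitrophenol | Oc1ccc(cc1Oc1ccc(Br)cc1Br)[N+](=O)[O-] | intermediate
8 | 2-(2,4-dibromophenoxy)-1-methoxy-4-nitrobenzene | COc1ccc(cc1Oc1ccc(Br)cc1Br)[N+](=O)[O-] | intermediate
9 | 3-(2,4-dibromophenoxy)-4-methoxyaniline | COc1ccc(N)cc1Oc1ccc(Br)cc1Br | intermediate
10 | 2,6-dibromo-3-(2,4-dibromophenoxy)-4-methoxyaniline | COc1cc(Br)c(N)c(Br)c1Oc1ccc(Br)cc1Br | intermediate
11 | 2,6-dibromo-3-(2,4-dibromophenoxy)-4-methoxybenzenediazonium bromide | COc1cc(Br)c([N+]#N)c(Br)c1Oc1ccc(Br)cc1Br.[Br-] | intermediate (not isolated)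
12 | 1,2,3-tribromo-4-(2,4-dibromophenoxy)-5-methoxybenzene | COc1cc(Br)c(Br)c(Br)c1Oc1ccc(Br)cc1Br | target

**Step count and risks**

Total steps: 6. Longest linear sequence: 6 steps (1 to 12).

Steps most likely to fail:

1. Step 2. In the partly aqueous medium the crossed condensation may be slow, so base-induced self-condensation of the ketone and decay of the nitromalonaldehyde anion could outrun ring closure. The fallback sets out from 1 and comes back at 8. Compound 1 would be O-arylated with purchased (2-methoxy-5-nitrophenyl)boronic acid under Chan–Lam conditions (Cu(OAc)2, pyridine, 4 Å molecular sieves, CH2Cl2, air, 25 °C). This forms the diaryl ether bond on a ready-made ring A and should leave the aryl bromides alone. No compound outside the list is formed on this detour (F0).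

2. Step 6. The hindered, strongly electrophilic diazonium ion may be lost to hydrodediazoniation by hydrogen abstraction from the solvent, or to attack at the para methoxy carbon, before bromine is transferred. The fallback sets out from 10 and comes back at 12. Compound 10 would be diazotised with NOBF4 in MeCN at −20 °C to 2,6-dibromo-3-(2,4-dibromophenoxy)-4-methoxybenzenediazonium tetrafluoroborate F1. This would be trapped in the same flask with diethylamine and K2CO3 as the stable, chromatographable (E)-1-[2,6-dibromo-3-(2,4-dibromophenoxy)-4-methoxyphenyl]-3,3-diethyltriaz-1-ene F2. The purified triazene would then be cleaved with bromotrimethylsilane in dry MeCN at 60 °C, which should give 12 under copper-free, anhydrous conditions with bromide as the only nucleophile.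

3. Step 5. Stoichiometric control may be lost on the very electron-rich free aminoanisole, through oxidation to quinone-imine-type material or a third bromination before the crowded C6 position has reacted. The fallback sets out from 9 and comes back at 10, introducing the bromines one at a time.
   - Compound 9 would be acetylated (Ac2O, pyridine) to N-[3-(2,4-dibromophenoxy)-4-methoxyphenyl]acetamide F3.
   - The oxidation-resistant anilide would be brominated once (Br2, NaOAc, AcOH) at C4, the carbon ortho to nitrogen and para to the aryloxy oxygen, to give N-[2-bromo-5-(2,4-dibromophenoxy)-4-methoxyphenyl]acetamide F4.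
   - Acidic hydrolysis (HCl, EtOH, reflux) would free 2-bromo-5-(2,4-dibromophenoxy)-4-methoxyaniline F5.
   - One equivalent of NBS would then brominate the single remaining ortho carbon C6 to reach 10.

**Further compounds**

F0 | step 2 | none | none
F1 | step 6 | 2,6-dibromo-3-(2,4-dibromophenoxy)-4-methoxybenzenediazonium tetrafluoroborate | COc1cc(Br)c([N+]#N)c(Br)c1Oc1ccc(Br)cc1Br.F[B-](F)(F)F
F2 | step 6 | (E)-1-[2,6-dibromo-3-(2,4-dibromophenoxy)-4-methoxyphenyl]-3,3-diethyltriaz-1-ene | CCN(CC)/N=N/c1c(Br)cc(OC)c(Oc2ccc(Br)cc2Br)c1Br
F3 | step 5 | N-[3-(2,4-dibromophenoxy)-4-methoxyphenyl]acetamide | COc1ccc(NC(C)=O)cc1Oc1ccc(Br)cc1Br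
F4 | step 5 | N-[2-bromo-5-(2,4-dibromophenoxy)-4-methoxyphenyl]acetamide | COc1cc(Br)c(NC(C)=O)cc1Oc1ccc(Br)cc1Br
F5 | step 5 | 2-bromo-5-(2,4-dibromophenoxy)-4-methoxyaniline | COc1cc(Br)c(N)cc1Oc1ccc(Br)cc1Br
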